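## Retrosynthetic overview

1. The target comes from its pentamethyl ether by cleaving five O–CH3 bonds last. That ether comes from 5,7,3',4'-tetramethoxy-8-(4-methoxybenzyl)flavone by adding the C3 hydroxyl (epoxidation of C2=C3, then acid opening).
2. The key disconnection is C4–C4a of ring C. The flavone is traced back to a (Z)-3-aryloxycinnamic acid, closed in the forward sense by intramolecular Friedel–Crafts acylation.
3. The feature used lies in ring A: C8a, which carries O1, sits between the benzyl-bearing C8 and C4a. In a 2-benzylphenol the oxygen therefore has only one unsubstituted ortho carbon, so connectivity decides 8-benzyl over 6-benzyl.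
4. O1–C2 is made by oxa-Michael addition of 3,5-dimethoxy-2-(4-methoxybenzyl)phenol to methyl 3-(3,4-dimethoxyphenyl)propiolate. The phenol comes from 4,6-dimethoxysalicylaldehyde and an aryl Grignard followed by ionic reduction; the propiolate comes from the arylacetylene.
5. Rings A, B and the benzyl arene are purchased. Ring C is the only ring built.

Key step: step 6

Remark: the target has no stereocentre and no stereoaxis, so it is achiral and needs no enantioselective step. The only lasting stereochemical element on the way is the alkene geometry of the aryloxycinnamate.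

## Route

Step 1
Reactants: 1 2-hydroxy-4,6-dimethoxybenzaldehyde; 2 4-methoxyphenylmagnesium bromide (commercial THF solution)
Product: 3 (±)-2-[hydroxy(4-methoxyphenyl)methyl]-3,5-dimethoxyphenol (used crude)
Conditions: 2 (2.3 equiv), THF, 0 °C → rt; sat. aq NH4Cl
Reagents that add atoms: none
Why: Grignard 1,2-addition to an aldehyde, in which the first equivalent of 2 only deprotonates the phenol and the second adds to the magnesium-chelated formyl group, giving a racemic carbinol centre that step 2 erases.

Step 2
Reactants: 3 (±)-2-[hydroxy(4-methoxyphenyl)methyl]-3,5-dimethoxyphenol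
Product: 4 3,5-dimethoxy-2-(4-methoxybenzyl)phenol
Conditions: Et3SiH (3 equiv), then TFA (5 equiv) added dropwise, CH2Cl2, 0 °C
Reagents that add atoms: none
Why: Ionic hydrogenation, in which the carbinol ionises to a benzhydryl cation (o-quinone methide form) stabilised by four oxygen donors and is trapped by silane hydride, with the silane present before the acid so that intermolecular Friedel–Crafts self-alkylation should not compete.

Step 3
Reactants: 5 4-ethynyl-1,2-dimethoxybenzene
Product: 7 methyl 3-(3,4-dimethoxyphenyl)prop-2-ynoate, via lithium acetylide 6 (not isolated)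
Conditions: n-BuLi (1.05 equiv), THF, −78 °C; ClCO2Me (1.3 equiv), −78 °C → rt
Reagents that add atoms: methyl chloroformate, COC(=O)Cl
Why: Deprotonation of the terminal alkyne and C-acylation of the lithium acetylide with a chloroformate is the standard alkynoate synthesis, and the aryl methyl ethers are inert to it.

Step 4
Reactants: 4 3,5-dimethoxy-2-(4-methoxybenzyl)phenol; 7 methyl 3-(3,4-dimethoxyphenyl)prop-2-ynoate
Product: 8 methyl (Z)-3-(3,4-dimethoxyphenyl)-3-[3,5-dimethoxy-2-(4-methoxybenzyl)phenoxy]acrylate
Conditions: 7 (1.2 equiv), Cs2CO3 (0.3 equiv), DMF, N2, 80 °C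
Reagents that add atoms: none
Why: Base-catalysed oxa-Michael addition of a phenoxide to an arylpropiolate (first half of the Ruhemann flavone synthesis) should put oxygen on the aryl-bearing alkyne carbon because only that gives an ester-stabilised allenolate, and both anti addition and the preference of the veratryl group to lie trans to the ester favour the Z alkene, while any E isomer can be carried on since step 6 is convergent.

Step 5
Reactants: 8 methyl (Z)-3-(3,4-dimethoxyphenyl)-3-[3,5-dimethoxy-2-(4-methoxybenzyl)phenoxy]acrylate
Product: 9 (Z)-3-(3,4-dimethoxyphenyl)-3-[3,5-dimethoxy-2-(4-methoxybenzyl)phenoxy]acrylic acid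
Conditions: LiOH·H2O (3 equiv), THF/MeOH/H2O, rt → 40 °C; 1 M HCl, 0 °C, to pH 3
Reagents that add atoms: lithium hydroxide, [Li+].[OH-]
Why: Ester saponification (BAc2) should outrun conjugate attack at the donor-substituted, fully substituted β-carbon, and cold acidification to pH 3 keeps the β-aryloxycinnamic acid from decarboxylating or hydrolysing at its enol ether.

Step 6
Reactants: 9 (Z)-3-(3,4-dimethoxyphenyl)-3-[3,5-dimethoxy-2-(4-methoxybenzyl)phenoxy]acrylic acid
Product: 11 5,7,3',4'-tetramethoxy-8-(4-methoxybenzyl)flavone, via acyl methanesulfonate 10 (not isolated)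
Conditions: Eaton's reagent (7.7 wt % P2O5 in MeSO3H), ca. 0.1 M, 0 °C → rt; poured onto ice-water
Reagents that add atoms: none
Why: The P2O5/MeSO3H medium dehydrates acid 9 to the acyl methanesulfonate 10, in equilibrium with its acylium ion, which attacks the phenoxy-ring carbon ortho to the ether oxygen (future C4a), and proton loss from the arenium ion forms C4–C4a and the 4-pyranone. This is an intramolecular Friedel–Crafts acylation, the second half of the Ruhemann flavone synthesis, known for β-aryloxycinnamic acids with sulfuric acid, polyphosphoric acid or acid chloride/AlCl3 and paralleled by the xanthone closure of 2-aryloxybenzoic acids. Ring C closes as a six-membered ring, formally 6-exo-trig at the acyl carbon (the C=O stays outside the new ring), with the Z alkene holding acyl carbon and arene within bonding distance, and no stereocentre is formed. Regioselectivity is secured by the substrate, because the second ortho carbon (future C8) carries the 4-methoxybenzyl group and the carbon between the two methoxy groups is para to the ether oxygen and out of reach, so the only acylable C–H is ortho to one methoxy group and para to the other. Chemoselectivity against the veratryl ring holds because that closure would need the E isomer and a strained five-membered indenone, and because the acylium ion has ArO+=C–CH=C=O character, so rotation about Cα–Cβ is easy and E material should drain into the flavone. Working at or below room temperature and quenching as soon as 9 is consumed limits ipso protonation at the benzyl-bearing carbon, and the product is shielded because its carbonyl is protonated and ring A is then deactivated.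

Step 7
Reactants: 11 5,7,3',4'-tetramethoxy-8-(4-methoxybenzyl)flavone
Product: 13 3-hydroxy-5,7,3',4'-tetramethoxy-8-(4-methoxybenzyl)flavone, via flavone 2,3-epoxide 12 (not isolated)
Conditions: DMDO (ca. 0.08 M in acetone, 3 equiv in portions), CH2Cl2, 0 °C → rt; evaporate; p-TsOH·H2O (10 mol %), CH2Cl2, rt
Reagents that add atoms: dimethyldioxirane, CC1(C)OO1
Why: Neutral electrophilic epoxidation of the enol-ether-like C2=C3 bond with a dioxirane, then acid-catalysed opening at C2 (cation stabilised by O1 and the veratryl ring) and loss of H3, is the known flavone-to-flavonol conversion, and the two centres of the racemic, necessarily cis-fused epoxide 12 vanish on re-aromatisation.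

Step 8
Reactants: 13 3-hydroxy-5,7,3',4'-tetramethoxy-8-(4-methoxybenzyl)flavone
Product: 14 8-(4-hydroxybenzyl)quercetin (target)
Conditions: BBr3 (12 equiv), CH2Cl2, −78 °C → rt; H2O, 0 °C
Reagents that add atoms: none
Why: Lewis-acid cleavage of aryl methyl ethers with BBr3 should remove all five methyl groups while the C8–CH2 carbon–carbon bond is untouched, and the aprotic conditions at or below room temperature avoid the pyranone ring opening that causes a Wessely–Moser 8-to-6 shift in hot HI or HBr.

## Compound list

1 | 2-hydroxy-4,6-dimethoxybenzaldehyde | COc1cc(O)c(C=O)c(OC)c1 | starting material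
2 | 4-methoxyphenylmagnesium bromide | COc1ccc([Mg]Br)cc1 | starting material
3 | (±)-2-[hydroxy(4-methoxyphenyl)methyl]-3,5-dimethoxyphenol (racemic) | COc1ccc(C(O)c2c(O)cc(OC)cc2OC)cc1 | intermediate
4 | 3,5-dimethoxy-2-(4-methoxybenzyl)phenol | COc1ccc(Cc2c(O)cc(OC)cc2OC)cc1 | intermediate
5 | 4-ethynyl-1,2-dimethoxybenzene | COc1ccc(C#C)cc1OC | starting material
6 | lithium (3,4-dimethoxyphenyl)acetylide (not isolated) | COc1ccc(C#C[Li])cc1OC | intermediate
7 | methyl 3-(3,4-dimethoxyphenyl)prop-2-ynoate | COC(=O)C#Cc1ccc(OC)c(OC)c1 | intermediate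
8 | methyl (Z)-3-(3,4-dimethoxyphenyl)-3-[3,5-dimethoxy-2-(4-methoxybenzyl)phenoxy]acrylate | COC(=O)/C=C(\Oc1cc(OC)cc(OC)c1Cc1ccc(OC)cc1)c1ccc(OC)c(OC)c1 | intermediate
9 | (Z)-3-(3,4-dimethoxyphenyl)-3-[3,5-dimethoxy-2-(4-methoxybenzyl)phenoxy]acrylic acid | OC(=O)/C=C(\Oc1cc(OC)cc(OC)c1Cc1ccc(OC)cc1)c1ccc(OC)c(OC)c1 | intermediate
10 | mixed anhydride of 9 with methanesulfonic acid (not isolated) | CS(=O)(=O)OC(=O)/C=C(\Oc1cc(OC)cc(OC)c1Cc1ccc(OC)cc1)c1ccc(OC)c(OC)c1 | intermediate
11 | 5,7,3',4'-tetramethoxy-8-(4-methoxybenzyl)flavone | COc1ccc(Cc2c(OC)cc(OC)c3c(=O)cc(-c4ccc(OC)c(OC)c4)oc23)cc1 | intermediate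
12 | 2,3-epoxide of 11 (racemic, cis-fused oxirane, one enantiomer drawn, not isolated) | O=C1[C@@H]2O[C@]2(c3ccc(OC)c(OC)c3)Oc4c(Cc5ccc(OC)cc5)c(OC)cc(OC)c14 | intermediate
13 | 3-hydroxy-5,7,3',4'-tetramethoxy-8-(4-methoxybenzyl)flavone | COc1ccc(Cc2c(OC)cc(OC)c3c(=O)c(O)c(-c4ccc(OC)c(OC)c4)oc23)cc1 | intermediate
14 | 8-(4-hydroxybenzyl)quercetin | O=c1c(O)c(-c2ccc(O)c(O)c2)oc2c(Cc3ccc(O)cc3)c(O)cc(O)c12 | target

## Step count and risks

Total step count: 8. Longest linear sequence: 7 (steps 1, 2, 4, 5, 6, 7, 8). Step 3 is the one-step side branch.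

**Step 6 (key step).** Three processes could compete in the strong acid. The 4-methoxybenzyl group could be lost or migrate, through ipso protonation or ipso acylation at the benzyl-bearing carbon followed by retro-Friedel–Crafts. The β-aryloxycinnamic acid could decarboxylate before it is activated. Intermolecular acylation could occur at the ring-A carbon between the two methoxy groups.

The fallback sets out from phenol 4 and closes ring C at O1–C2 instead:
- C-acetylation ortho to the hydroxyl (Ac2O, BF3·OEt2; O-acetylation and Fries shift under boron chelation) would give 1-[2-hydroxy-4,6-dimethoxy-3-(4-methoxybenzyl)phenyl]ethanone F1.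
- Claisen–Schmidt condensation with 3,4-dimethoxybenzaldehyde (KOH, EtOH, rt) would give (E)-3-(3,4-dimethoxyphenyl)-1-[2-hydroxy-4,6-dimethoxy-3-(4-methoxybenzyl)phenyl]prop-2-en-1-one F2.
- Oxidative cyclisation with catalytic I2 in DMSO at 130 °C comes back to the route at flavone 11.

**Step 4.** The conjugate addition could be slow and reversible. The alkyne is deactivated by the donor veratryl group, the phenoxide is hindered by its ortho benzyl group, and acyl transfer from the ester to the phenoxide could compete.

The fallback sets out from propiolate 7, with phenol 4 as partner: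
- Hydroiodination (NaI, AcOH, 100 °C, anti addition) would give methyl (Z)-3-(3,4-dimethoxyphenyl)-3-iodoacrylate F3.
- Ullmann-type vinyl C–O coupling with 4 (CuI, N,N-dimethylglycine, Cs2CO3, dioxane, 90 °C), with retention of alkene geometry, comes back to the route at ester 8.

**Step 7.** Epoxidation of the vinylogous ester double bond could remain incomplete. The excess dioxirane could also oxidise the electron-rich arenes or the doubly benzylic CH2.

The fallback sets out from flavone 11:
- Carbonyl-directed deprotonation with LDA (THF, −78 °C) would give 3-lithio-5,7,3',4'-tetramethoxy-8-(4-methoxybenzyl)flavone F4.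
- Trapping with B(OMe)3 would give dimethyl [5,7,3',4'-tetramethoxy-8-(4-methoxybenzyl)flavon-3-yl]boronate F5.
- Oxidation with H2O2/AcOH (boron-to-oxygen 1,2-shift) comes back to the route at flavonol 13.

## Further compounds

F1 | step 6 | 1-[2-hydroxy-4,6-dimethoxy-3-(4-methoxybenzyl)phenyl]ethanone | CC(=O)c1c(O)c(Cc2ccc(OC)cc2)c(OC)cc1OC
F2 | step 6 | (E)-3-(3,4-dimethoxyphenyl)-1-[2-hydroxy-4,6-dimethoxy-3-(4-methoxybenzyl)phenyl]prop-2-en-1-one | COc1ccc(/C=C/C(=O)c2c(O)c(Cc3ccc(OC)cc3)c(OC)cc2OC)cc1OC
F3 | step 4 | methyl (Z)-3-(3,4-dimethoxyphenyl)-3-iodoacrylate | COC(=O)/C=C(\I)c1ccc(OC)c(OC)c1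
F4 | step 7 | 3-lithio-5,7,3',4'-tetramethoxy-8-(4-methoxybenzyl)flavone | COc1ccc(Cc2c(OC)cc(OC)c3c(=O)c([Li])c(-c4ccc(OC)c(OC)c4)oc23)cc1
F5 | step 7 | dimethyl [5,7,3',4'-tetramethoxy-8-(4-methoxybenzyl)flavon-3-yl]boronate | COB(OC)c1c(-c2ccc(OC)c(OC)c2)oc2c(Cc3ccc(OC)cc3)c(OC)cc(OC)c2c1=O
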